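**Retrosynthetic overview**

1. The target is cut back at the phenolic silyl ether, the acetate, and the C7–O bond, which comes from a C7–B bond by oxidation with retention.
2. Feature used: C8' (CH–CH3), C8 (CH–CH3) and C7 (CH–OAc on ring A, the 3,4-dimethoxyphenyl ring) are three contiguous, all-syn CH carbons. Each can enter as the carbon of LiCHCl2 inserted into a C–B bond, and the last boron sits on C7 where the acetoxy oxygen belongs.
3. Key disconnections, as three Matteson cycles on one (R,R)-diol boronic ester: C7–ring A and C8–C7; C8–C9 and C8'–C8; C8'–C7' and C9'–C8'. This leads back to the methylboronic ester, the ring B benzyl Grignard reagent (from vanillin), MeMgBr and the ring A aryl Grignard reagent.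
4. No ring is formed; rings A and B are bought as 4-bromo-1,2-dimethoxybenzene and vanillin.

Key step: step 7

Remark: lignan numbering is used (C7 = CH(OAc) on ring A; C8, C8' = CH(CH3) with methyls C9, C9'; C7' = CH2 on ring B, the 4-hydroxy-3-methoxyphenyl ring). A boron on C7 ranks below carbon, so the CIP label of C8 reads R in boronic ester 16 and S in alcohol 17 with no change in geometry. The three insertion/displacement cycles are run as one telescoped operation and counted as one step; boronic esters 12 and 14 are bench-stable and can be taken out as checkpoints. The (R,R)-diol → (S)-α-chloro boronic ester correlation is taken from the established empirical rule for these diol esters, not re-derived.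

**Route**

Step 1
Reactants: 1 methylboronic acid; 2 (1R,2R)-1,2-dicyclohexylethane-1,2-diol
Product: 3 (4R,5R)-4,5-dicyclohexyl-2-methyl-1,3,2-dioxaborolane
Conditions: MgSO4, Et2O, rt
Reagents that add atoms: none
Why: Condensation of a boronic acid with a 1,2-diol to the cyclic boronic ester is driven to completion by the desiccant and leaves the two diol stereocentres untouched.

Step 2
Reactants: 4 vanillin
Product: 5 3-methoxy-4-(triisopropylsilyloxy)benzaldehyde
Conditions: TIPSCl, imidazole, DMF, rt
Reagents that add atoms: chlorotriisopropylsilane, CC(C)[Si](Cl)(C(C)C)C(C)C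
Why: Imidazole-mediated silylation of the phenol gives an aryl triisopropylsilyl ether that should withstand organometallic bases and mild peroxide oxidation and still leave with fluoride at the end.

Step 3
Reactants: 5 3-methoxy-4-(triisopropylsilyloxy)benzaldehyde
Product: 6 [3-methoxy-4-(triisopropylsilyloxy)phenyl]methanol
Conditions: NaBH4, MeOH, 0 °C
Reagents that add atoms: none
Why: Borohydride reduction of an aryl aldehyde to the benzylic alcohol is fast and does not disturb the silyl ether.

Step 4
Reactants: 6 [3-methoxy-4-(triisopropylsilyloxy)phenyl]methanol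
Product: 7 4-(chloromethyl)-2-methoxy-1-(triisopropylsilyloxy)benzene
Conditions: SOCl2, DMF (cat.), CH2Cl2, 0 °C; volatiles removed, used crude
Reagents that add atoms: thionyl chloride, O=S(Cl)Cl
Why: Deoxychlorination through the chlorosulfite is rapid for an electron-rich benzylic alcohol, the by-products are gases, and the aryl triisopropylsilyl ether tolerates brief exposure to anhydrous HCl.

Step 5
Reactants: 7 4-(chloromethyl)-2-methoxy-1-(triisopropylsilyloxy)benzene
Product: 8 [3-methoxy-4-(triisopropylsilyloxy)benzyl]magnesium chloride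
Conditions: Mg turnings (excess, I2-activated), THF, 0 °C, slow addition; titrated before use
Reagents that add atoms: magnesium, [Mg]
Why: Grignard formation by magnesium insertion into a benzylic chloride, where the chloride (not the bromide), dilution, low temperature and excess metal hold back Wurtz coupling.

Step 6
Reactants: 9 4-bromo-1,2-dimethoxybenzene
Product: 10 (3,4-dimethoxyphenyl)magnesium bromide
Conditions: Mg turnings, I2 (cat.), THF, rt → 40 °C
Reagents that add atoms: magnesium, [Mg]
Why: Standard Grignard formation from an electron-rich aryl bromide, which has no competing reactive site.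

Step 7
Reactants: 3 (4R,5R)-4,5-dicyclohexyl-2-methyl-1,3,2-dioxaborolane; 8 [3-methoxy-4-(triisopropylsilyloxy)benzyl]magnesium chloride; 10 (3,4-dimethoxyphenyl)magnesium bromide
Product: 16 (4R,5R)-4,5-dicyclohexyl-2-[(1R,2R,3R)-1-(3,4-dimethoxyphenyl)-4-[3-methoxy-4-(triisopropylsilyloxy)phenyl]-2,3-dimethylbutyl]-1,3,2-dioxaborolane, via first α-chloro boronic ester 11 (not isolated), via propan-2-yl boronic ester 12 (not isolated), via second α-chloro boronic ester 13 (not isolated), via butan-2-yl boronic ester 14 (not isolated), via third α-chloro boronic ester 15 (not isolated)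
Conditions: three cycles, crude intermediates carried on after extractive work-up: (a) CH2Cl2, n-BuLi, THF, −100 °C, then the boronic ester, then ZnCl2, −100 °C → rt; (b) RMgX, THF, −78 °C → rt, aq NH4Cl; RMgX = 8 (cycle 1), MeMgBr (cycle 2), 10 (cycle 3)
Reagents that add atoms: dichloromethane, ClCCl (used as dichloromethyllithium, [Li]C(Cl)Cl, made with n-BuLi); methylmagnesium bromide, C[Mg]Br
Why: Each cycle is a Matteson homologation in which LiCHCl2 adds to boron to give a dichloromethyl borate, ZnCl2 assists loss of one diastereotopic chloride as the carbon ligand migrates with retention to give the (S)-α-chloro boronic ester expected for an (R,R)-diol ester, and the Grignard reagent then forms a second borate whose 1,2-shift displaces the remaining chloride with inversion. The closest known reaction type is exactly this iterative Matteson homologation of C2-symmetric diol boronic esters for contiguous stereocentres, so the sequence is known chemistry on a new chain, and no ring closes. C8' is set in cycle 1 (methyl migrates, benzyl enters, R), C8 in cycle 2 (the C8' carbon migrates, methyl enters) and C7 in cycle 3 (the C8 carbon migrates, aryl enters, R), each by the diol on boron, while the migrating carbon keeps its configuration in every insertion. The selectivity needed is reagent-controlled choice between the two chlorides despite an increasingly branched migrating group; it is secured by the C2 symmetry of the diol, which makes both faces of boron equivalent, and by ZnCl2, which speeds the selective shift and ties up the chloride that would epimerise the α-chloro boronic esters. The order of partners (methyl on boron then benzyl; chain then methyl; chain then aryl) is what lets a single hand of the diol give the all-syn triad, and the aryl silyl ether and methyl ethers are inert to LiCHCl2 and Grignard reagents at these temperatures.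

Step 8
Reactants: 16 (4R,5R)-4,5-dicyclohexyl-2-[(1R,2R,3R)-1-(3,4-dimethoxyphenyl)-4-[3-methoxy-4-(triisopropylsilyloxy)phenyl]-2,3-dimethylbutyl]-1,3,2-dioxaborolane
Product: 17 (1R,2S,3R)-1-(3,4-dimethoxyphenyl)-4-[3-methoxy-4-(triisopropylsilyloxy)phenyl]-2,3-dimethylbutan-1-ol
Conditions: NaBO3·4H2O, THF/H2O, rt
Reagents that add atoms: sodium perborate, [Na+].[Na+].O[B-]1(O)OO[B-](O)(O)OO1
Why: Perborate oxidation of the organoboron compound proceeds by addition of hydroperoxide to boron and migration of C7 from boron to oxygen with retention, so the 7R alcohol should form without touching C8 or C8', and the near-neutral medium spares the aryl silyl ether.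

Step 9
Reactants: 17 (1R,2S,3R)-1-(3,4-dimethoxyphenyl)-4-[3-methoxy-4-(triisopropylsilyloxy)phenyl]-2,3-dimethylbutan-1-ol
Product: 18 (1R,2S,3R)-1-(3,4-dimethoxyphenyl)-4-[3-methoxy-4-(triisopropylsilyloxy)phenyl]-2,3-dimethylbutyl acetate
Conditions: Ac2O, pyridine, DMAP (cat.), CH2Cl2, 0 °C → rt
Reagents that add atoms: acetic anhydride, CC(=O)OC(C)=O
Why: DMAP-catalysed acylation of the secondary benzylic alcohol under basic conditions forms the ester at oxygen only, so no stereocentre is touched and the electron-rich benzylic position is never ionised.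

Step 10
Reactants: 18 (1R,2S,3R)-1-(3,4-dimethoxyphenyl)-4-[3-methoxy-4-(triisopropylsilyloxy)phenyl]-2,3-dimethylbutyl acetate
Product: 19 (1R,2S,3R)-1-(3,4-dimethoxyphenyl)-4-(4-hydroxy-3-methoxyphenyl)-2,3-dimethylbutyl acetate
Conditions: Bu4NF, AcOH (1:1), THF, 0 °C
Reagents that add atoms: none
Why: Fluoride cleavage of an aryl silyl ether is fast because phenoxide is a good leaving group, and the acetic acid buffer protonates the phenoxide at once so that the benzylic acetate should neither migrate nor hydrolyse.

**Compound list**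

1 | methylboronic acid | CB(O)O | starting material
2 | (1R,2R)-1,2-dicyclohexylethane-1,2-diol | O[C@H](C1CCCCC1)[C@H](O)C1CCCCC1 | starting material
3 | (4R,5R)-4,5-dicyclohexyl-2-methyl-1,3,2-dioxaborolane | CB1O[C@H](C2CCCCC2)[C@H](O1)C2CCCCC2 | intermediate
4 | vanillin (4-hydroxy-3-methoxybenzaldehyde) | COc1cc(C=O)ccc1O | starting material
5 | 3-methoxy-4-(triisopropylsilyloxy)benzaldehyde | COc1cc(C=O)ccc1O[Si](C(C)C)(C(C)C)C(C)C | intermediate
6 | [3-methoxy-4-(triisopropylsilyloxy)phenyl]methanol | COc1cc(CO)ccc1O[Si](C(C)C)(C(C)C)C(C)C | intermediate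
7 | 4-(chloromethyl)-2-methoxy-1-(triisopropylsilyloxy)benzene | COc1cc(CCl)ccc1O[Si](C(C)C)(C(C)C)C(C)C | intermediate
8 | [3-methoxy-4-(triisopropylsilyloxy)benzyl]magnesium chloride | COc1cc(C[Mg]Cl)ccc1O[Si](C(C)C)(C(C)C)C(C)C | intermediate
9 | 4-bromo-1,2-dimethoxybenzene | COc1ccc(Br)cc1OC | starting material
10 | (3,4-dimethoxyphenyl)magnesium bromide | COc1ccc([Mg]Br)cc1OC | intermediate
11 | (4R,5R)-2-[(1S)-1-chloroethyl]-4,5-dicyclohexyl-1,3,2-dioxaborolane | C[C@@H](Cl)B1O[C@H](C2CCCCC2)[C@H](O1)C2CCCCC2 | intermediate
12 | (4R,5R)-4,5-dicyclohexyl-2-[(2R)-1-[3-methoxy-4-(triisopropylsilyloxy)phenyl]propan-2-yl]-1,3,2-dioxaborolane | COc1cc(C[C@@H](C)B2O[C@H](C3CCCCC3)[C@H](O2)C3CCCCC3)ccc1O[Si](C(C)C)(C(C)C)C(C)C | intermediate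
13 | (4R,5R)-2-[(1S,2R)-1-chloro-3-[3-methoxy-4-(triisopropylsilyloxy)phenyl]-2-methylpropyl]-4,5-dicyclohexyl-1,3,2-dioxaborolane | COc1cc(C[C@@H](C)[C@@H](Cl)B2O[C@H](C3CCCCC3)[C@H](O2)C3CCCCC3)ccc1O[Si](C(C)C)(C(C)C)C(C)C | intermediate
14 | (4R,5R)-4,5-dicyclohexyl-2-[(2S,3R)-4-[3-methoxy-4-(triisopropylsilyloxy)phenyl]-3-methylbutan-2-yl]-1,3,2-dioxaborolane | COc1cc(C[C@@H](C)[C@H](C)B2O[C@H](C3CCCCC3)[C@H](O2)C3CCCCC3)ccc1O[Si](C(C)C)(C(C)C)C(C)C | intermediate
15 | (4R,5R)-2-[(1S,2S,3R)-1-chloro-4-[3-methoxy-4-(triisopropylsilyloxy)phenyl]-2,3-dimethylbutyl]-4,5-dicyclohexyl-1,3,2-dioxaborolane | COc1cc(C[C@@H](C)[C@H](C)[C@@H](Cl)B2O[C@H](C3CCCCC3)[C@H](O2)C3CCCCC3)ccc1O[Si](C(C)C)(C(C)C)C(C)C | intermediate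
16 | (4R,5R)-4,5-dicyclohexyl-2-[(1R,2R,3R)-1-(3,4-dimethoxyphenyl)-4-[3-methoxy-4-(triisopropylsilyloxy)phenyl]-2,3-dimethylbutyl]-1,3,2-dioxaborolane | COc1cc(C[C@@H](C)[C@H](C)[C@@H](B2O[C@H](C3CCCCC3)[C@H](O2)C3CCCCC3)c2ccc(OC)c(OC)c2)ccc1O[Si](C(C)C)(C(C)C)C(C)C | intermediate
17 | (1R,2S,3R)-1-(3,4-dimethoxyphenyl)-4-[3-methoxy-4-(triisopropylsilyloxy)phenyl]-2,3-dimethylbutan-1-ol | COc1cc(C[C@@H](C)[C@H](C)[C@@H](O)c2ccc(OC)c(OC)c2)ccc1O[Si](C(C)C)(C(C)C)C(C)C | intermediate
18 | (1R,2S,3R)-1-(3,4-dimethoxyphenyl)-4-[3-methoxy-4-(triisopropylsilyloxy)phenyl]-2,3-dimethylbutyl acetate | COc1cc(C[C@@H](C)[C@H](C)[C@@H](OC(C)=O)c2ccc(OC)c(OC)c2)ccc1O[Si](C(C)C)(C(C)C)C(C)C | intermediate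
19 | (1R,2S,3R)-1-(3,4-dimethoxyphenyl)-4-(4-hydroxy-3-methoxyphenyl)-2,3-dimethylbutyl acetate | COc1cc(C[C@@H](C)[C@H](C)[C@@H](OC(C)=O)c2ccc(OC)c(OC)c2)ccc1O | target

**Step count**

Total: 10 steps. Longest linear sequence: 8 steps (vanillin 4 → 19 through steps 2, 3, 4, 5, 7, 8, 9, 10).

**Steps most likely to fail**

Step 7. In the third cycle the borate formed from the β-branched α-chloro boronic ester and the aryl Grignard reagent may rearrange slowly. That would leave time for chloride-induced epimerisation at C7 or for migration of a ring oxygen in place of the aryl group, and reagent control could also erode as the migrating group becomes more branched. Fallback: the sequence is stopped after the third insertion at 15, and C7 is set by carbonyl addition instead of a 1,2-shift on boron. Oxidation of 15 with H2O2 in pH 8 phosphate buffer/THF at 0 °C should give the aldehyde (2S,3R)-4-[3-methoxy-4-(triisopropylsilyloxy)phenyl]-2,3-dimethylbutanal F1. Addition of 10 in THF at −78 °C should then follow the Felkin–Anh mode, anti to the C8' branch, which leads to the 7,8-syn alcohol. The route is rejoined at 17 after chromatographic removal of the minor C7 epimer (1S,2S,3R)-1-(3,4-dimethoxyphenyl)-4-[3-methoxy-4-(triisopropylsilyloxy)phenyl]-2,3-dimethylbutan-1-ol F2.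

Step 8. Oxidation of the hindered dioxaborolane may be slow under perborate, and more forcing basic peroxide risks partial loss of the aryl silyl group or protodeboronation at the electron-rich benzylic carbon. Fallback: the protecting-group plan is changed so that loss of the silyl group is intended. From 16, NaOH/H2O2 in THF (0 °C → rt, finished with Bu4NF if silyl ether remains) should give the phenol alcohol (1R,2S,3R)-1-(3,4-dimethoxyphenyl)-4-(4-hydroxy-3-methoxyphenyl)-2,3-dimethylbutan-1-ol F3. Acetylation of both hydroxyl groups (Ac2O, pyridine, DMAP) should give the diacetate (1R,2S,3R)-4-(4-acetoxy-3-methoxyphenyl)-1-(3,4-dimethoxyphenyl)-2,3-dimethylbutyl acetate F4. Chemoselective aminolysis of the aryl acetate with pyrrolidine in CH2Cl2 at 0 °C, which leaves the secondary alkyl acetate, rejoins the route at 19.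

Step 5. Magnesium insertion into the electron-rich benzylic chloride may be accompanied by Wurtz homocoupling, giving a low and variable titre that starves the first displacement of step 7. Fallback: the benzyl nucleophile is made by tin–lithium exchange, where no benzylic halide is present when the carbanion forms. From 7, Bu3SnLi (from Bu3SnH and LDA) in THF at −78 °C should give tributyl{[3-methoxy-4-(triisopropylsilyloxy)phenyl]methyl}stannane F5. Treatment with n-BuLi in THF at −78 °C should give [3-methoxy-4-(triisopropylsilyloxy)benzyl]lithium F6, which is added to 11 in place of 8 in the first cycle of step 7 and rejoins the route at 12.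

**Further compounds**

F1 | step 7 | (2S,3R)-4-[3-methoxy-4-(triisopropylsilyloxy)phenyl]-2,3-dimethylbutanal | COc1cc(C[C@@H](C)[C@H](C)C=O)ccc1O[Si](C(C)C)(C(C)C)C(C)C
F2 | step 7 | (1S,2S,3R)-1-(3,4-dimethoxyphenyl)-4-[3-methoxy-4-(triisopropylsilyloxy)phenyl]-2,3-dimethylbutan-1-ol | COc1cc(C[C@@H](C)[C@H](C)[C@H](O)c2ccc(OC)c(OC)c2)ccc1O[Si](C(C)C)(C(C)C)C(C)C
F3 | step 8 | (1R,2S,3R)-1-(3,4-dimethoxyphenyl)-4-(4-hydroxy-3-methoxyphenyl)-2,3-dimethylbutan-1-ol | COc1cc(C[C@@H](C)[C@H](C)[C@@H](O)c2ccc(OC)c(OC)c2)ccc1O
F4 | step 8 | (1R,2S,3R)-4-(4-acetoxy-3-methoxyphenyl)-1-(3,4-dimethoxyphenyl)-2,3-dimethylbutyl acetate | COc1cc(C[C@@H](C)[C@H](C)[C@@H](OC(C)=O)c2ccc(OC)c(OC)c2)ccc1OC(C)=O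
F5 | step 5 | tributyl{[3-methoxy-4-(triisopropylsilyloxy)phenyl]methyl}stannane | COc1cc(C[Sn](CCCC)(CCCC)CCCC)ccc1O[Si](C(C)C)(C(C)C)C(C)C
F6 | step 5 | [3-methoxy-4-(triisopropylsilyloxy)benzyl]lithium | COc1cc(C[Li])ccc1O[Si](C(C)C)(C(C)C)C(C)C
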